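**Retrosynthetic overview**
- Last: global desilylation; the enone comes from the hindered ring aldehyde by Ni/Cr alkenylation with a C5 alkenyl iodide and oxidation.
- Key bond C(=O)–CH2: cobalt-catalysed aldehyde C–H addition (cis-1,4-hydroacylation) of a ring dialdehyde to an aryl diene, which also sets the Z trisubstituted alkene.
- Dialdehyde: ozonolysis of an enantioenriched bicyclo[3.3.0]octene, made from a meso ketone by chiral lithium amide deprotonation and enol triflate reduction; this fixes both quaternary centres.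
- Rings: ring A (cyclopentane) is bought as 1,2-dimethylcyclopentene; a cyclobutanone is fused on by [2+2], expanded to cyclopentanone ring B and later cleaved; the arene comes from o-cresol, the diene by Suzuki coupling.

Assumption: the (R,R) antipode of the lithium amide in step 4 is chosen by analogy with related bicyclic ketones (its enantiomer is used if the sense of induction is reversed), and diazomethane is used as a freshly prepared ether solution.

**Route**

Step 1
Reactants: 1 1,2-dimethylcyclopentene; 2 trichloroacetyl chloride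
Product: 4 rac-(1R,5S)-7,7-dichloro-1,5-dimethylbicyclo[3.2.0]heptan-6-one (cis ring fusion), via dichloroketene 3 (not isolated)
Conditions: Zn–Cu couple, POCl3, Et2O, reflux
Reagents that add atoms: none
Why: Dichloroketene made in situ adds to the electron-rich tetrasubstituted alkene in a thermal ketene–alkene [2+2] cycloaddition, and suprafacial addition to the alkene makes the ring fusion, and so the two methyl groups, cis.

Step 2
Reactants: 4 rac-(1R,5S)-7,7-dichloro-1,5-dimethylbicyclo[3.2.0]heptan-6-one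
Product: 5 rac-(1R,5R)-2,2-dichloro-1,5-dimethylbicyclo[3.3.0]octan-3-one (cis ring fusion)
Conditions: CH2N2, Et2O, MeOH (cat.), 0 °C
Reagents that add atoms: diazomethane, C=[N+]=[N-]
Why: Diazomethane ring expansion (Tiffeneau–Demjanov type) of the activated α,α-dichlorocyclobutanone is regioselective because the electron-rich quaternary carbon migrates in preference to CCl2, with retention, so the cis fusion is kept.

Step 3
Reactants: 5 rac-(1R,5R)-2,2-dichloro-1,5-dimethylbicyclo[3.3.0]octan-3-one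
Product: 6 (1R,5S)-1,5-dimethylbicyclo[3.3.0]octan-3-one (meso, cis)
Conditions: Zn dust, AcOH, 70 °C
Reagents that add atoms: none
Why: Reductive dechlorination of the α,α-dichloro ketone by zinc gives the meso ketone without touching the quaternary carbons.

Step 4
Reactants: 6 (1R,5S)-1,5-dimethylbicyclo[3.3.0]octan-3-one
Product: 8 (1R,5S)-1,5-dimethylbicyclo[3.3.0]oct-2-en-3-yl trifluoromethanesulfonate, via lithium enolate 7 (not isolated)
Conditions: (R,R)-bis(1-phenylethyl)amine, n-BuLi, LiCl, THF, −78 °C; then PhNTf2, −78 → 0 °C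
Reagents that add atoms: N-phenylbis(trifluoromethanesulfonimide), O=S(=O)(N(c1ccccc1)S(=O)(=O)C(F)(F)F)C(F)(F)F
Why: Asymmetric deprotonation of the meso ketone by the C2-symmetric chiral lithium amide removes one of the two enantiotopic α-protons, which fixes the absolute configuration of both quaternary centres at once, and O-triflation of the enolate preserves it.

Step 5
Reactants: 8 (1R,5S)-1,5-dimethylbicyclo[3.3.0]oct-2-en-3-yl trifluoromethanesulfonate
Product: 9 (1R,5S)-1,5-dimethylbicyclo[3.3.0]oct-2-ene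
Conditions: Pd(OAc)2 (5 mol %), PPh3, Bu3N, HCO2H, DMF, 60 °C
Reagents that add atoms: none
Why: Palladium-catalysed formate reduction of the enol triflate (oxidative addition, decarboxylation to Pd–H, reductive elimination) replaces OTf by H without moving the double bond or touching the stereocentres.

Step 6
Reactants: 9 (1R,5S)-1,5-dimethylbicyclo[3.3.0]oct-2-ene
Product: 11 (1S,2S)-1,2-dimethyl-2-(2-oxoethyl)cyclopentane-1-carbaldehyde, via secondary ozonide 10 (not isolated)
Conditions: O3, CH2Cl2, −78 °C; then PPh3, −78 °C → rt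
Reagents that add atoms: ozone, [O-][O+]=O
Why: Ozonolysis with reductive work-up (Criegee mechanism) cleaves ring B to a neopentyl formyl group and an unhindered CH2CHO group, both quaternary centres being non-epimerisable.

Step 7
Reactants: 12 2-methylphenol
Product: 13 2-bromo-6-methylphenol
Conditions: NBS, i-Pr2NH (10 mol %), CH2Cl2, 0 °C
Reagents that add atoms: N-bromosuccinimide, O=C1CCC(=O)N1Br
Why: Amine-mediated ortho-selective electrophilic bromination of the phenol puts bromine on the only free ortho position.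

Step 8
Reactants: 13 2-bromo-6-methylphenol
Product: 14 2-bromo-6-methyl-1,4-benzoquinone
Conditions: Co(salen) (10 mol %), O2 (1 atm), DMF, rt
Reagents that add atoms: dioxygen, O=O
Why: Cobalt–salen-catalysed aerobic phenol oxidation gives the para-quinone because both ortho positions are blocked.

Step 9
Reactants: 14 2-bromo-6-methyl-1,4-benzoquinone
Product: 15 2-bromo-6-methylbenzene-1,4-diol
Conditions: Na2S2O4, EtOAc/H2O, rt
Reagents that add atoms: none
Why: Dithionite reduction converts the quinone cleanly into the hydroquinone.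

Step 10
Reactants: 15 2-bromo-6-methylbenzene-1,4-diol
Product: 16 1-bromo-2,5-bis(tert-butyldimethylsilyloxy)-3-methylbenzene
Conditions: TBSCl, imidazole, DMF, rt → 40 °C
Reagents that add atoms: tert-butyldimethylsilyl chloride, CC(C)(C)[Si](C)(C)Cl
Why: Imidazole-assisted silylation protects both phenols as ethers that survive the later steps and fall to fluoride at the end.

Step 11
Reactants: 17 2-methylbut-1-en-3-yne
Product: 18 (E)-4,4,5,5-tetramethyl-2-(3-methylbuta-1,3-dien-1-yl)-1,3,2-dioxaborolane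
Conditions: pinacolborane, Cp2Zr(H)Cl (5 mol %), Et3N (10 mol %), neat, 50 °C
Reagents that add atoms: pinacolborane, CC1(C)OBOC1(C)C
Why: Zirconium-catalysed syn hydroboration of the terminal alkyne gives the (E)-dienylboronate and leaves the 1,1-disubstituted alkene alone.

Step 12
Reactants: 16 1-bromo-2,5-bis(tert-butyldimethylsilyloxy)-3-methylbenzene; 18 (E)-4,4,5,5-tetramethyl-2-(3-methylbuta-1,3-dien-1-yl)-1,3,2-dioxaborolane
Product: 19 (E)-1-[2,5-bis(tert-butyldimethylsilyloxy)-3-methylphenyl]-3-methylbuta-1,3-diene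
Conditions: Pd(OAc)2 (3 mol %), 2-dicyclohexylphosphino-2′,6′-dimethoxybiphenyl (6 mol %), K3PO4, toluene/H2O, 70 °C
Reagents that add atoms: none
Why: Suzuki–Miyaura cross-coupling joins the aryl bromide and the alkenylboronate with retention of the (E) geometry.

Step 13
Reactants: 11 (1S,2S)-1,2-dimethyl-2-(2-oxoethyl)cyclopentane-1-carbaldehyde; 19 (E)-1-[2,5-bis(tert-butyldimethylsilyloxy)-3-methylphenyl]-3-methylbuta-1,3-diene
Product: 20 (1S,2S)-2-[(4Z)-6-[2,5-bis(tert-butyldimethylsilyloxy)-3-methylphenyl]-4-methyl-2-oxohex-4-en-1-yl]-1,2-dimethylcyclopentane-1-carbaldehyde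
Conditions: CoI2 (10 mol %), 1,2-bis(dicyclohexylphosphino)ethane (10 mol %), Zn powder (20 mol %), THF, 40 °C; 19 (1.3 equiv)
Reagents that add atoms: none
Why: Proposed new method: a monovalent cobalt–bisphosphine catalyst binds the diene s-cis and couples its unsubstituted CH2 terminus oxidatively with the unhindered aldehyde (the neopentyl formyl group is too shielded), β-hydride elimination of the cobalt alkoxide then gives the ketone and an allyl cobalt hydride whose fully substituted C2 terminus blocks C–H formation there, so hydrogen goes to the benzylic terminus and the two CH2 groups held cis in the metallacycle stay cis (Z alkene, which cannot scramble without a tertiary σ-allyl); the closest known reaction type is the cobalt-catalysed hydroacylation of 1,3-dienes with non-chelating aldehydes through an oxidative-cyclisation pathway, which has not been shown for 2-substituted 1-aryl dienes, for 1,4-selectivity with aliphatic aldehydes, or for a dialdehyde.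

Step 14
Reactants: 21 2-methylbut-3-yn-2-ol
Product: 22 triethyl[(2-methylbut-3-yn-2-yl)oxy]silane
Conditions: TESOTf, 2,6-lutidine, CH2Cl2, 0 °C
Reagents that add atoms: triethylsilyl trifluoromethanesulfonate, CC[Si](CC)(CC)OS(=O)(=O)C(F)(F)F
Why: Silyl triflate silylation protects the tertiary alcohol.

Step 15
Reactants: 22 triethyl[(2-methylbut-3-yn-2-yl)oxy]silane
Product: 24 (E)-triethyl[(4-iodo-2-methylbut-3-en-2-yl)oxy]silane, via alkenylzirconocene chloride 23 (not isolated)
Conditions: Cp2Zr(H)Cl, THF, rt; then I2, 0 °C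
Reagents that add atoms: iodine, [I][I]
Why: Hydrozirconation (syn, metal at the terminal carbon) followed by iodinolysis with retention gives the (E)-alkenyl iodide.

Step 16
Reactants: 20 (1S,2S)-2-[(4Z)-6-[2,5-bis(tert-butyldimethylsilyloxy)-3-methylphenyl]-4-methyl-2-oxohex-4-en-1-yl]-1,2-dimethylcyclopentane-1-carbaldehyde; 24 (E)-triethyl[(4-iodo-2-methylbut-3-en-2-yl)oxy]silane
Product: 26 (4Z)-6-[2,5-bis(tert-butyldimethylsilyloxy)-3-methylphenyl]-1-[(1S,2S)-2-[(2E)-1-hydroxy-4-methyl-4-(triethylsilyloxy)pent-2-en-1-yl]-1,2-dimethylcyclopentyl]-4-methylhex-4-en-2-one (both carbinol epimers), via alkenylchromium dichloride 25 (not isolated)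
Conditions: CrCl2 (6 equiv), NiCl2 (2 mol %), DMSO, rt; 24 (3 equiv)
Reagents that add atoms: none
Why: Nozaki–Hiyama–Kishi coupling, in which the nickel-catalysed alkenylchromium species adds to the aldehyde and not to the enolisable β,γ-unsaturated ketone; the new carbinol centre is a mixture and is removed in step 17.

Step 17
Reactants: 26 (4Z)-6-[2,5-bis(tert-butyldimethylsilyloxy)-3-methylphenyl]-1-[(1S,2S)-2-[(2E)-1-hydroxy-4-methyl-4-(triethylsilyloxy)pent-2-en-1-yl]-1,2-dimethylcyclopentyl]-4-methylhex-4-en-2-one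
Product: 27 (2E)-1-[(1S,2S)-2-[(4Z)-6-[2,5-bis(tert-butyldimethylsilyloxy)-3-methylphenyl]-4-methyl-2-oxohex-4-en-1-yl]-1,2-dimethylcyclopentyl]-4-methyl-4-(triethylsilyloxy)pent-2-en-1-one
Conditions: Dess–Martin periodinane, pyridine, CH2Cl2, 0 °C
Reagents that add atoms: none
Why: Dess–Martin oxidation turns the allylic alcohol into the (E)-enone under near-neutral conditions that leave the β,γ-unsaturated ketone unconjugated.

Step 18
Reactants: 27 (2E)-1-[(1S,2S)-2-[(4Z)-6-[2,5-bis(tert-butyldimethylsilyloxy)-3-methylphenyl]-4-methyl-2-oxohex-4-en-1-yl]-1,2-dimethylcyclopentyl]-4-methyl-4-(triethylsilyloxy)pent-2-en-1-one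
Product: 28 (2E)-1-[(1S,2S)-2-[(4Z)-6-(2,5-dihydroxy-3-methylphenyl)-4-methyl-2-oxohex-4-en-1-yl]-1,2-dimethylcyclopentyl]-4-hydroxy-4-methylpent-2-en-1-one
Conditions: Bu4NF, AcOH (1:1), degassed THF, 0 °C → rt
Reagents that add atoms: none
Why: Fluoride-mediated cleavage removes the two aryl silyl ethers and the tertiary triethylsilyl ether, with acetic acid buffering to prevent base-induced migration of the β,γ double bond and air oxidation of the hydroquinone.

**Compound list**
1 | 1,2-dimethylcyclopentene | CC1=C(C)CCC1 | starting material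
2 | trichloroacetyl chloride | ClC(Cl)(Cl)C(Cl)=O | starting material
3 | dichloroketene | ClC(Cl)=C=O | intermediate
4 | rac-(1R,5S)-7,7-dichloro-1,5-dimethylbicyclo[3.2.0]heptan-6-one (cis fusion; one enantiomer drawn) | O=C1[C@@]2(C)CCC[C@@]2(C)C1(Cl)Cl | intermediate
5 | rac-(1R,5R)-2,2-dichloro-1,5-dimethylbicyclo[3.3.0]octan-3-one (cis fusion; one enantiomer drawn) | O=C1C[C@@]2(C)CCC[C@@]2(C)C1(Cl)Cl | intermediate
6 | (1R,5S)-1,5-dimethylbicyclo[3.3.0]octan-3-one (meso, cis) | O=C1C[C@@]2(C)CCC[C@@]2(C)C1 | intermediate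
7 | lithium (1R,5S)-1,5-dimethylbicyclo[3.3.0]oct-2-en-3-olate | [Li+].[O-]C1=C[C@@]2(C)CCC[C@@]2(C)C1 | intermediate
8 | (1R,5S)-1,5-dimethylbicyclo[3.3.0]oct-2-en-3-yl trifluoromethanesulfonate | O=S(=O)(OC1=C[C@@]2(C)CCC[C@@]2(C)C1)C(F)(F)F | intermediate
9 | (1R,5S)-1,5-dimethylbicyclo[3.3.0]oct-2-ene | C1=C[C@@]2(C)CCC[C@@]2(C)C1 | intermediate
10 | secondary ozonide of 9 (1,2,4-trioxolane spanning the former C2 and C3) | O1C2C[C@]3(C)CCC[C@]3(C)C1OO2 | intermediate
11 | (1S,2S)-1,2-dimethyl-2-(2-oxoethyl)cyclopentane-1-carbaldehyde | O=CC[C@]1(C)CCC[C@]1(C)C=O | intermediate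
12 | 2-methylphenol (o-cresol) | Cc1ccccc1O | starting material
13 | 2-bromo-6-methylphenol | Cc1cccc(Br)c1O | intermediate
14 | 2-bromo-6-methyl-1,4-benzoquinone | CC1=CC(=O)C=C(Br)C1=O | intermediate
15 | 2-bromo-6-methylbenzene-1,4-diol | Cc1cc(O)cc(Br)c1O | intermediate
16 | 1-bromo-2,5-bis(tert-butyldimethylsilyloxy)-3-methylbenzene | Cc1cc(O[Si](C)(C)C(C)(C)C)cc(Br)c1O[Si](C)(C)C(C)(C)C | intermediate
17 | 2-methylbut-1-en-3-yne | CC(=C)C#C | starting material
18 | (E)-4,4,5,5-tetramethyl-2-(3-methylbuta-1,3-dien-1-yl)-1,3,2-dioxaborolane | CC(=C)/C=C/B1OC(C)(C)C(C)(C)O1 | intermediate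
19 | (E)-1-[2,5-bis(tert-butyldimethylsilyloxy)-3-methylphenyl]-3-methylbuta-1,3-diene | CC(=C)/C=C/c1cc(O[Si](C)(C)C(C)(C)C)cc(C)c1O[Si](C)(C)C(C)(C)C | intermediate
20 | (1S,2S)-2-[(4Z)-6-[2,5-bis(tert-butyldimethylsilyloxy)-3-methylphenyl]-4-methyl-2-oxohex-4-en-1-yl]-1,2-dimethylcyclopentane-1-carbaldehyde | C/C(=C/Cc1cc(O[Si](C)(C)C(C)(C)C)cc(C)c1O[Si](C)(C)C(C)(C)C)CC(=O)C[C@]1(C)CCC[C@]1(C)C=O | intermediate
21 | 2-methylbut-3-yn-2-ol | CC(C)(O)C#C | starting material
22 | triethyl[(2-methylbut-3-yn-2-yl)oxy]silane | CC[Si](CC)(CC)OC(C)(C)C#C | intermediate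
23 | (E)-[3-methyl-3-(triethylsilyloxy)but-1-en-1-yl]zirconocene chloride | CC[Si](CC)(CC)OC(C)(C)/C=C/[Zr+2]Cl.c1cc[cH-]c1.c1cc[cH-]c1 | intermediate
24 | (E)-triethyl[(4-iodo-2-methylbut-3-en-2-yl)oxy]silane | CC[Si](CC)(CC)OC(C)(C)/C=C/I | intermediate
25 | (E)-[3-methyl-3-(triethylsilyloxy)but-1-en-1-yl]chromium dichloride | CC[Si](CC)(CC)OC(C)(C)/C=C/[Cr](Cl)Cl | intermediate
26 | (4Z)-6-[2,5-bis(tert-butyldimethylsilyloxy)-3-methylphenyl]-1-[(1S,2S)-2-[(2E)-1-hydroxy-4-methyl-4-(triethylsilyloxy)pent-2-en-1-yl]-1,2-dimethylcyclopentyl]-4-methylhex-4-en-2-one (both carbinol epimers) | C/C(=C/Cc1cc(O[Si](C)(C)C(C)(C)C)cc(C)c1O[Si](C)(C)C(C)(C)C)CC(=O)C[C@]1(C)CCC[C@]1(C)C(O)/C=C/C(C)(C)O[Si](CC)(CC)CC | intermediate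
27 | (2E)-1-[(1S,2S)-2-[(4Z)-6-[2,5-bis(tert-butyldimethylsilyloxy)-3-methylphenyl]-4-methyl-2-oxohex-4-en-1-yl]-1,2-dimethylcyclopentyl]-4-methyl-4-(triethylsilyloxy)pent-2-en-1-one | C/C(=C/Cc1cc(O[Si](C)(C)C(C)(C)C)cc(C)c1O[Si](C)(C)C(C)(C)C)CC(=O)C[C@]1(C)CCC[C@]1(C)C(=O)/C=C/C(C)(C)O[Si](CC)(CC)CC | intermediate
28 | (2E)-1-[(1S,2S)-2-[(4Z)-6-(2,5-dihydroxy-3-methylphenyl)-4-methyl-2-oxohex-4-en-1-yl]-1,2-dimethylcyclopentyl]-4-hydroxy-4-methylpent-2-en-1-one | C/C(=C/Cc1cc(O)cc(C)c1O)CC(=O)C[C@]1(C)CCC[C@]1(C)C(=O)/C=C/C(C)(C)O | target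

**Step count and risks**

Total step count: 18. Longest linear sequence: 10 steps (1–6, 13, 16, 17, 18).

Steps most likely to fail:

1. Step 13 (the proposed new step). The risks are hydrogen delivery to C2 instead of C4 (1,2-adduct), intramolecular Tishchenko lactonisation of the dialdehyde and diene dimerisation. The fallback uses known chemistry, sets out from 11 (with 19 and 24) and returns at 27. Nickel-catalysed reductive three-component coupling of 11, 19 and Et3SiH, with Ni(cod)2 and the carbene from 1,3-bis(2,6-diisopropylphenyl)imidazolium chloride and KOt-Bu in THF, is a known reaction type that joins an aldehyde to the unsubstituted diene terminus as the cis-1,4 adduct; it gives the homoallylic triethylsilyl ether aldehyde F1. Nozaki–Hiyama–Kishi coupling of F1 with 24 (CrCl2, NiCl2 cat., DMSO) gives the allylic alcohol F2. Pyridinium p-toluenesulfonate in MeOH/CH2Cl2 at 0 °C removes the secondary triethylsilyl group selectively and gives the diol F3, and Dess–Martin oxidation of both secondary alcohols gives 27.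

2. Step 4. Deprotonation next to a quaternary carbon may be slow, and external triflation may erode the ee. The fallback sets out from 6 and returns at 11, bypassing steps 4 to 6. The same chiral lithium amide is used under internal-quench conditions (TMSCl present, THF, −78 °C) to give the trimethylsilyl enol ether F4. Ozonolysis of F4 followed by NaBH4 and acidic work-up gives the δ-lactone F5, which can be recrystallised to raise the ee. LiAlH4 reduction gives the diol F6, and Swern oxidation ((COCl)2, DMSO, Et3N) gives 11.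

3. Step 16. Addition to a formyl group flanked by two quaternary carbons may stall. The fallback sets out from 20 and returns at 27, replacing carbonyl addition by acyl cross-coupling. Pinnick oxidation of 20 (NaClO2, NaH2PO4, 2-methylbut-2-ene) gives the carboxylic acid F7, and 1-chloro-N,N,2-trimethylprop-1-en-1-amine in CH2Cl2 converts it into the acid chloride F8 under neutral conditions. Hydrostannation of 22 (Bu3SnH, PdCl2(PPh3)2 cat.) gives the (E)-alkenylstannane F9, and Stille coupling of F8 with F9 (Pd2(dba)3, AsPh3, toluene, 60 °C) gives 27.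

Further compounds
F1 | step 13 | (1S,2S)-2-[(4Z)-6-[2,5-bis(tert-butyldimethylsilyloxy)-3-methylphenyl]-4-methyl-2-(triethylsilyloxy)hex-4-en-1-yl]-1,2-dimethylcyclopentane-1-carbaldehyde (both epimers at the silyloxy carbon) | C/C(=C/Cc1cc(O[Si](C)(C)C(C)(C)C)cc(C)c1O[Si](C)(C)C(C)(C)C)CC(O[Si](CC)(CC)CC)C[C@]1(C)CCC[C@]1(C)C=O
F2 | step 13 | (2E)-1-[(1S,2S)-2-[(4Z)-6-[2,5-bis(tert-butyldimethylsilyloxy)-3-methylphenyl]-4-methyl-2-(triethylsilyloxy)hex-4-en-1-yl]-1,2-dimethylcyclopentyl]-4-methyl-4-(triethylsilyloxy)pent-2-en-1-ol | C/C(=C/Cc1cc(O[Si](C)(C)C(C)(C)C)cc(C)c1O[Si](C)(C)C(C)(C)C)CC(O[Si](CC)(CC)CC)C[C@]1(C)CCC[C@]1(C)C(O)/C=C/C(C)(C)O[Si](CC)(CC)CC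
F3 | step 13 | (4Z)-6-[2,5-bis(tert-butyldimethylsilyloxy)-3-methylphenyl]-1-[(1S,2S)-2-[(2E)-1-hydroxy-4-methyl-4-(triethylsilyloxy)pent-2-en-1-yl]-1,2-dimethylcyclopentyl]-4-methylhex-4-en-2-ol | C/C(=C/Cc1cc(O[Si](C)(C)C(C)(C)C)cc(C)c1O[Si](C)(C)C(C)(C)C)CC(O)C[C@]1(C)CCC[C@]1(C)C(O)/C=C/C(C)(C)O[Si](CC)(CC)CC
F4 | step 4 | trimethyl{[(1R,5S)-1,5-dimethylbicyclo[3.3.0]oct-2-en-3-yl]oxy}silane | C[Si](C)(C)OC1=C[C@@]2(C)CCC[C@@]2(C)C1
F5 | step 4 | (4aS,7aS)-4a,7a-dimethylhexahydrocyclopenta[c]pyran-3(1H)-one | O=C1C[C@]2(C)CCC[C@]2(C)CO1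
F6 | step 4 | 2-[(1S,2S)-2-(hydroxymethyl)-1,2-dimethylcyclopentyl]ethan-1-ol | OCC[C@]1(C)CCC[C@]1(C)CO
F7 | step 16 | (1S,2S)-2-[(4Z)-6-[2,5-bis(tert-butyldimethylsilyloxy)-3-methylphenyl]-4-methyl-2-oxohex-4-en-1-yl]-1,2-dimethylcyclopentane-1-carboxylic acid | C/C(=C/Cc1cc(O[Si](C)(C)C(C)(C)C)cc(C)c1O[Si](C)(C)C(C)(C)C)CC(=O)C[C@]1(C)CCC[C@]1(C)C(=O)O
F8 | step 16 | (1S,2S)-2-[(4Z)-6-[2,5-bis(tert-butyldimethylsilyloxy)-3-methylphenyl]-4-methyl-2-oxohex-4-en-1-yl]-1,2-dimethylcyclopentane-1-carbonyl chloride | C/C(=C/Cc1cc(O[Si](C)(C)C(C)(C)C)cc(C)c1O[Si](C)(C)C(C)(C)C)CC(=O)C[C@]1(C)CCC[C@]1(C)C(=O)Cl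
F9 | step 16 | (E)-tributyl[3-methyl-3-(triethylsilyloxy)but-1-en-1-yl]stannane | CCCC[Sn](CCCC)(CCCC)/C=C/C(C)(C)O[Si](CC)(CC)CC
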